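**Retrosynthetic overview** (isochromene numbering: O2, C1, C3, C4, C4a, C5, C6, C7, C8, C8a)
1. Target 25 ⇒ desilylation and acylation of the (7S)-tertiary alcohol 13 with (2E,4S)-2,4-dimethyldec-2-enoic acid 22 (auxiliary methylation, then Wittig).
2. 13 ⇒ monocyclic pyran keto-aldehyde 12 by an enantioselective carbene-catalysed intramolecular aldehyde–ketone benzoin: the C7–C8 bond closes the carbocycle C4a–C5–C6–C7–C8–C8a and creates C7 in one isomerisation.
3. Enabling feature: the acyloin C8(=O)–C7(OH)(CH3) inside the carbocycle, flanked by C6=O. Opened at C7–C8 it becomes a formyl group on pyran carbon C8a and the methyl ketone of a 1,2-diketone hung on C5.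
4. 12 ⇒ pyranone ester 6 by 1,2-alkynylation with ester reduction, Meyer–Schuster rearrangement, C5 chlorination and oxidation.
5. Ring order: arene (purchased) → pyran ring (step 3) → carbocycle (step 8).

Key step: step 8

Remark 1: compounds 7–11 are carried as racemates or diastereomer mixtures and the exocyclic C4a=C5 geometry of 10–12 is left undefined, because these sp3 centres are erased in steps 5 and 7 and the push–pull alkene isomerises.
Remark 2: the sense of induction of the triazolium catalyst on this substrate has to be confirmed by experiment; both antipodes are commercial, and the one that delivers 7S is used.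

**Step 1**
Reactants: 1 2-hydroxy-6-methylbenzoic acid
Product: 2 tert-butyldimethylsilyl 2-[(tert-butyldimethylsilyl)oxy]-6-methylbenzoate
Conditions: TBSCl (2.4 equiv), imidazole (5 equiv), DMF, 23 °C
Reagents that add atoms: tert-butyldimethylsilyl chloride, C[Si](C)(Cl)C(C)(C)C
Why: Imidazole-promoted O-silylation masks the phenol for the whole route and gives the silyl ester needed for acid-free acyl chloride formation.

**Step 2**
Reactants: 2 tert-butyldimethylsilyl 2-[(tert-butyldimethylsilyl)oxy]-6-methylbenzoate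
Product: 3 2-[(tert-butyldimethylsilyl)oxy]-6-methylbenzoyl chloride
Conditions: (COCl)2 (1.2 equiv), DMF (cat.), CH2Cl2, 0 °C → 23 °C
Reagents that add atoms: oxalyl chloride, ClC(=O)C(=O)Cl
Why: Vilsmeier-type activation converts a silyl ester directly into the acyl chloride with loss of the silyl chloride, so no free HCl is formed and the aryl silyl ether should survive.

**Step 3**
Reactants: 3 2-[(tert-butyldimethylsilyl)oxy]-6-methylbenzoyl chloride; 4 ethyl 2-[(dimethylamino)methylidene]-3-oxobutanoate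
Product: 6 ethyl 6-{2-[(tert-butyldimethylsilyl)oxy]-6-methylphenyl}-4-oxo-4H-pyran-3-carboxylate, via acylated enaminone 5 (not isolated)
Conditions: LiHMDS (2.5 equiv) added to 3 + 4, THF, −78 °C → −20 °C; then 1 M aq. HCl/Et2O, 0 °C → 23 °C
Reagents that add atoms: none
Why: γ-Deprotonation of the enaminone and C-acylation of the dienolate, then acid-induced addition–elimination of the new enol oxygen at the aminomethylene carbon, is the established enaminone route to 3-carbethoxy-4-pyranones and fixes the aryl group at C3 and the future C8 carbon at C8a without regiochemical ambiguity.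

**Step 4**
Reactants: 6 ethyl 6-{2-[(tert-butyldimethylsilyl)oxy]-6-methylphenyl}-4-oxo-4H-pyran-3-carboxylate; 7 (±)-but-3-yn-2-ol
Product: 9 6-{2-[(tert-butyldimethylsilyl)oxy]-6-methylphenyl}-4-(3-hydroxybut-1-yn-1-yl)-3-(hydroxymethyl)-4H-pyran-4-ol (diastereomer mixture, used crude), via alkynyl carbinol ester 8 (not isolated)
Conditions: 7 (1.6 equiv), n-BuLi (3.2 equiv), THF, −78 °C; anhydrous CeCl3 (1.7 equiv), −78 °C; 6, −78 °C; pH 7 buffer; crude in CH2Cl2, DIBAL-H (5 equiv), −78 °C → −20 °C; Rochelle salt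
Reagents that add atoms: none
Why: The alkynylcerium reagent is a hard, weakly basic nucleophile that should add 1,2 to the pyranone carbonyl (future C4a) and not 1,4 at the ester-activated C1–H, and DIBAL-H then reduces the ester to the allylic alcohol while C6 is still an alkyne carbon and cannot be reduced.

**Step 5**
Reactants: 9 6-{2-[(tert-butyldimethylsilyl)oxy]-6-methylphenyl}-4-(3-hydroxybut-1-yn-1-yl)-3-(hydroxymethyl)-4H-pyran-4-ol
Product: 10 1-[6-{2-[(tert-butyldimethylsilyl)oxy]-6-methylphenyl}-3-(hydroxymethyl)-4H-pyran-4-ylidene]-3-hydroxybutan-2-one (racemic)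
Conditions: TsOH·H2O (10 mol %), THF/H2O (9:1), 0 °C → 23 °C
Reagents that add atoms: water, O
Why: Meyer–Schuster rearrangement: the tertiary carbinol ionises very easily because the cation is pyrylium-stabilised, water adds at the distal alkyne carbon (C6) and the allenol tautomerises to the conjugated (pyranylidene)methyl ketone, which is the thermodynamic sink.

**Step 6**
Reactants: 10 1-[6-{2-[(tert-butyldimethylsilyl)oxy]-6-methylphenyl}-3-(hydroxymethyl)-4H-pyran-4-ylidene]-3-hydroxybutan-2-one
Product: 11 1-chloro-1-[6-{2-[(tert-butyldimethylsilyl)oxy]-6-methylphenyl}-3-(hydroxymethyl)-4H-pyran-4-ylidene]-3-hydroxybutan-2-one (racemic)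
Conditions: NCS (1.05 equiv), CH2Cl2, 0 °C
Reagents that add atoms: N-chlorosuccinimide, O=C1CCC(=O)N1Cl
Why: Electrophilic chlorination should occur at C5, the α-carbon of the vinylogous ester and the most nucleophilic, least hindered carbon of the push–pull system (as in α-halogenation of enaminones); C4 is shielded by the twisted ortho,ortho′-disubstituted aryl group.

**Step 7**
Reactants: 11 1-chloro-1-[6-{2-[(tert-butyldimethylsilyl)oxy]-6-methylphenyl}-3-(hydroxymethyl)-4H-pyran-4-ylidene]-3-hydroxybutan-2-one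
Product: 12 6-{2-[(tert-butyldimethylsilyl)oxy]-6-methylphenyl}-4-(1-chloro-2,3-dioxobutylidene)-4H-pyran-3-carbaldehyde (achiral, used at once)
Conditions: Dess–Martin periodinane (2.5 equiv), NaHCO3, CH2Cl2, 0 °C → 23 °C
Reagents that add atoms: none
Why: Dess–Martin oxidation under buffered, non-acidic conditions converts the primary allylic alcohol into the C8 aldehyde and the α-hydroxy ketone into the C6/C7 1,2-diketone in one operation.

**Step 8**
Reactants: 12 6-{2-[(tert-butyldimethylsilyl)oxy]-6-methylphenyl}-4-(1-chloro-2,3-dioxobutylidene)-4H-pyran-3-carbaldehyde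
Product: 13 (7S)-3-{2-[(tert-butyldimethylsilyl)oxy]-6-methylphenyl}-5-chloro-7-hydroxy-7-methyl-6H-isochromene-6,8(7H)-dione
Conditions: cis-2-phenyl-5a,10b-dihydro-4H,6H-indeno[2,1-b][1,2,4]triazolo[4,3-d][1,4]oxazin-2-ium tetrafluoroborate (15 mol %, its enantiomer chosen for (7S)-13), Et3N (15 mol %), toluene, 23 °C, Ar
Reagents that add atoms: none
Why: The triazolylidene adds to the C8 formyl group and proton transfer gives the Breslow intermediate, whose nucleophilic C8 attacks the C7 ketone of the 1,2-diketone; release of the carbene leaves the C8 ketone, so the C7–C8 bond, the carbocycle and the tertiary carbinol arise in one isomerisation. The closest known reaction type is the carbene-catalysed intramolecular crossed aldehyde–ketone benzoin cyclisation, which gives six-membered α-hydroxy ketones with a methyl-bearing quaternary carbinol using aminoindanol-derived triazolium salts. The ring C8–C8a–C4a–C5–C6–C7 closes by 6-exo-trig addition to the C7 carbonyl. C7 is the only new stereocentre and is controlled by the chiral catalyst, which selects the enantiotopic face of the C7 ketone in the hydrogen-bonded addition transition state. The step needs C7 over C6 and acyl-anion over homoenolate reactivity: C7 is the more electrophilic carbonyl (α-dicarbonyl, whereas C6 is a vinylogous ester carbonyl) and leads to the six- and not the five-membered ring, and the enal β-carbon C1 bears oxygen while C8a is fully substituted, which disfavours β-umpolung. Only the E isomer of 12 can cyclise, but the push–pull C4a=C5 bond should isomerise under the conditions so that both isomers funnel to 13.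

**Step 9**
Reactants: 14 (S)-4-benzyl-1,3-oxazolidin-2-one; 15 octanoyl chloride
Product: 16 (S)-4-benzyl-3-octanoyl-1,3-oxazolidin-2-one
Conditions: n-BuLi (1.05 equiv), THF, −78 °C; then 15, −78 °C → 0 °C
Reagents that add atoms: none
Why: N-acylation of the lithiated oxazolidinone is the standard entry to the chiral imide.

**Step 10**
Reactants: 16 (S)-4-benzyl-3-octanoyl-1,3-oxazolidin-2-one
Product: 17 (S)-4-benzyl-3-[(2S)-2-methyloctanoyl]-1,3-oxazolidin-2-one
Conditions: NaHMDS (1.1 equiv), THF, −78 °C; MeI (4 equiv), −78 °C → −40 °C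
Reagents that add atoms: iodomethane, CI
Why: Oxazolidinone-auxiliary (Evans) alkylation: the chelated Z-enolate is methylated on the face opposite the benzyl group, which sets the 2S centre (the later C4′).

**Step 11**
Reactants: 17 (S)-4-benzyl-3-[(2S)-2-methyloctanoyl]-1,3-oxazolidin-2-one
Product: 18 (S)-2-methyloctan-1-ol
Conditions: LiBH4 (1.5 equiv), H2O (1.5 equiv), Et2O, 0 °C
Reagents that add atoms: none
Why: Reductive cleavage of the imide gives the primary alcohol without touching the α-stereocentre and returns the auxiliary.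

**Step 12**
Reactants: 18 (S)-2-methyloctan-1-ol; 19 ethyl 2-(triphenyl-λ5-phosphanylidene)propanoate
Product: 21 ethyl (2E,4S)-2,4-dimethyldec-2-enoate, via (S)-2-methyloctanal 20 (not isolated)
Conditions: Dess–Martin periodinane (1.2 equiv), NaHCO3, CH2Cl2, 0 °C → 23 °C; then 19 (1.5 equiv), 23 °C
Reagents that add atoms: none
Why: Oxidation with in situ Wittig olefination by the stabilised ylide should give the E-trisubstituted enoate and traps the α-chiral aldehyde before it can epimerise.

**Step 13**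
Reactants: 21 ethyl (2E,4S)-2,4-dimethyldec-2-enoate
Product: 22 (2E,4S)-2,4-dimethyldec-2-enoic acid
Conditions: LiOH·H2O (3 equiv), THF/MeOH/H2O, 23 °C; then 1 M HCl to pH 3
Reagents that add atoms: lithium hydroxide, [Li+].[OH-]
Why: Saponification; the γ-stereocentre is not acidic under these conditions and the E geometry is retained.

**Step 14**
Reactants: 13 (7S)-3-{2-[(tert-butyldimethylsilyl)oxy]-6-methylphenyl}-5-chloro-7-hydroxy-7-methyl-6H-isochromene-6,8(7H)-dione; 22 (2E,4S)-2,4-dimethyldec-2-enoic acid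
Product: 24 (7S)-3-{2-[(tert-butyldimethylsilyl)oxy]-6-methylphenyl}-5-chloro-7-methyl-6,8-dioxo-7,8-dihydro-6H-isochromen-7-yl (2E,4S)-2,4-dimethyldec-2-enoate, via acyl chloride 23 (not isolated)
Conditions: 22, (COCl)2 (1.2 equiv), DMF (cat.), CH2Cl2, 0 °C → 23 °C, evaporate; then 13, DMAP (3 equiv), CH2Cl2, 0 °C → 23 °C
Reagents that add atoms: none
Why: DMAP-mediated acylation of the tertiary 7-hydroxy group of this ring system with acyl chlorides is standard; DMAP as the only base limits γ-deprotonation of the acylpyridinium ion, and the quaternary C7 cannot epimerise.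

**Step 15**
Reactants: 24 (7S)-3-{2-[(tert-butyldimethylsilyl)oxy]-6-methylphenyl}-5-chloro-7-methyl-6,8-dioxo-7,8-dihydro-6H-isochromen-7-yl (2E,4S)-2,4-dimethyldec-2-enoate
Product: 25 (7S)-5-chloro-3-(2-hydroxy-6-methylphenyl)-7-methyl-6,8-dioxo-7,8-dihydro-6H-isochromen-7-yl (2E,4S)-2,4-dimethyldec-2-enoate (CNP0323429.2)
Conditions: HF·pyridine, THF/pyridine, 0 °C → 23 °C
Reagents that add atoms: none
Why: Fluoride cleaves the aryl silyl ether under buffered conditions that should leave the amine-sensitive pyran, the vinyl chloride and the tertiary ester untouched.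

**Compound list**
1 | 2-hydroxy-6-methylbenzoic acid | Cc1cccc(O)c1C(=O)O | starting material
2 | tert-butyldimethylsilyl 2-[(tert-butyldimethylsilyl)oxy]-6-methylbenzoate | Cc1cccc(O[Si](C)(C)C(C)(C)C)c1C(=O)O[Si](C)(C)C(C)(C)C | intermediate
3 | 2-[(tert-butyldimethylsilyl)oxy]-6-methylbenzoyl chloride | Cc1cccc(O[Si](C)(C)C(C)(C)C)c1C(Cl)=O | intermediate
4 | ethyl 2-[(dimethylamino)methylidene]-3-oxobutanoate | CCOC(=O)C(=CN(C)C)C(C)=O | starting material
5 | ethyl 5-{2-[(tert-butyldimethylsilyl)oxy]-6-methylphenyl}-2-[(dimethylamino)methylidene]-3,5-dioxopentanoate (formed as lithium enolate) | CCOC(=O)C(=CN(C)C)C(=O)CC(=O)c1c(C)cccc1O[Si](C)(C)C(C)(C)C | intermediate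
6 | ethyl 6-{2-[(tert-butyldimethylsilyl)oxy]-6-methylphenyl}-4-oxo-4H-pyran-3-carboxylate | CCOC(=O)C1=COC(c2c(C)cccc2O[Si](C)(C)C(C)(C)C)=CC1=O | intermediate
7 | (±)-but-3-yn-2-ol | CC(O)C#C | starting material
8 | ethyl 6-{2-[(tert-butyldimethylsilyl)oxy]-6-methylphenyl}-4-hydroxy-4-(3-hydroxybut-1-yn-1-yl)-4H-pyran-3-carboxylate (diastereomer mixture) | CCOC(=O)C1=COC(c2c(C)cccc2O[Si](C)(C)C(C)(C)C)=CC1(O)C#CC(C)O | intermediate
9 | 6-{2-[(tert-butyldimethylsilyl)oxy]-6-methylphenyl}-4-(3-hydroxybut-1-yn-1-yl)-3-(hydroxymethyl)-4H-pyran-4-ol (diastereomer mixture) | OCC1=COC(c2c(C)cccc2O[Si](C)(C)C(C)(C)C)=CC1(O)C#CC(C)O | intermediate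
10 | 1-[6-{2-[(tert-butyldimethylsilyl)oxy]-6-methylphenyl}-3-(hydroxymethyl)-4H-pyran-4-ylidene]-3-hydroxybutan-2-one (racemic, alkene isomers interconvert) | OCC1=COC(c2c(C)cccc2O[Si](C)(C)C(C)(C)C)=CC1=CC(=O)C(C)O | intermediate
11 | 1-chloro-1-[6-{2-[(tert-butyldimethylsilyl)oxy]-6-methylphenyl}-3-(hydroxymethyl)-4H-pyran-4-ylidene]-3-hydroxybutan-2-one (racemic, alkene isomers interconvert) | OCC1=COC(c2c(C)cccc2O[Si](C)(C)C(C)(C)C)=CC1=C(Cl)C(=O)C(C)O | intermediate
12 | 6-{2-[(tert-butyldimethylsilyl)oxy]-6-methylphenyl}-4-(1-chloro-2,3-dioxobutylidene)-4H-pyran-3-carbaldehyde (achiral, alkene isomers interconvert) | O=CC1=COC(c2c(C)cccc2O[Si](C)(C)C(C)(C)C)=CC1=C(Cl)C(=O)C(C)=O | intermediate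
13 | (7S)-3-{2-[(tert-butyldimethylsilyl)oxy]-6-methylphenyl}-5-chloro-7-hydroxy-7-methyl-6H-isochromene-6,8(7H)-dione | O[C@@]1(C)C(=O)C2=COC(c3c(C)cccc3O[Si](C)(C)C(C)(C)C)=CC2=C(Cl)C1=O | intermediate
14 | (S)-4-benzyl-1,3-oxazolidin-2-one | O=C1OC[C@H](Cc2ccccc2)N1 | starting material
15 | octanoyl chloride | CCCCCCCC(=O)Cl | starting material
16 | (S)-4-benzyl-3-octanoyl-1,3-oxazolidin-2-one | O=C1OC[C@H](Cc2ccccc2)N1C(=O)CCCCCCC | intermediate
17 | (S)-4-benzyl-3-[(2S)-2-methyloctanoyl]-1,3-oxazolidin-2-one | O=C1OC[C@H](Cc2ccccc2)N1C(=O)[C@@H](C)CCCCCC | intermediate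
18 | (S)-2-methyloctan-1-ol | CCCCCC[C@H](C)CO | intermediate
19 | ethyl 2-(triphenyl-λ5-phosphanylidene)propanoate | CCOC(=O)C(C)=P(c1ccccc1)(c1ccccc1)c1ccccc1 | starting material
20 | (S)-2-methyloctanal | CCCCCC[C@H](C)C=O | intermediate
21 | ethyl (2E,4S)-2,4-dimethyldec-2-enoate | CCCCCC[C@H](C)/C=C(\C)C(=O)OCC | intermediate
22 | (2E,4S)-2,4-dimethyldec-2-enoic acid | CCCCCC[C@H](C)/C=C(\C)C(=O)O | intermediate
23 | (2E,4S)-2,4-dimethyldec-2-enoyl chloride | CCCCCC[C@H](C)/C=C(\C)C(Cl)=O | intermediate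
24 | (7S)-3-{2-[(tert-butyldimethylsilyl)oxy]-6-methylphenyl}-5-chloro-7-methyl-6,8-dioxo-7,8-dihydro-6H-isochromen-7-yl (2E,4S)-2,4-dimethyldec-2-enoate | CCCCCC[C@H](C)/C=C(\C)C(=O)O[C@@]1(C)C(=O)C2=COC(c3c(C)cccc3O[Si](C)(C)C(C)(C)C)=CC2=C(Cl)C1=O | intermediate
25 | (7S)-5-chloro-3-(2-hydroxy-6-methylphenyl)-7-methyl-6,8-dioxo-7,8-dihydro-6H-isochromen-7-yl (2E,4S)-2,4-dimethyldec-2-enoate | CCCCCC[C@H](C)/C=C(\C)C(=O)O[C@@]1(C)C(=O)C2=COC(c3c(C)cccc3O)=CC2=C(Cl)C1=O | target

**Step count and risks**
Total steps: 15. Longest linear sequence: 10 steps (steps 1–8, 14, 15).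

Most likely to fail, in this order:

1. Step 8. The carbene may be diverted by reversible addition at C1 or by base-induced enolisation of the diketone, E/Z equilibration of 12 may be slow, and retro-benzoin may erode the enantiomeric purity. The fallback avoids carbene catalysis and takes the C7 configuration from a separation. It sets out from 11: MnO2 (CH2Cl2) oxidises only the primary allylic alcohol to give the hydroxy keto aldehyde F1. Catalytic DBU in THF at 0 °C then closes the ring by intramolecular aldol addition of the α-hydroxy ketone (through its enediolate at C7) to the C8 aldehyde, giving the racemic 7,8-diol F2. MnO2 oxidation of the allylic C8 carbinol gives the racemic α-ketol F3. Acylation of F3 with acyl chloride 23 and DMAP gives two C7-epimeric esters; chromatography separates the 7R epimer F4 from 24, where the fallback rejoins the route.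

2. Step 4. The acetylide may add in conjugate fashion at the ester-activated C1–H with ring opening, and carbinols 8 and 9 may ionise too early on work-up. The fallback forms the C4a=C5 bond without adding a carbon nucleophile to the ring. It sets out from 6: Lawesson's reagent (toluene, 80 °C) gives the pyran-4-thione F5. S-alkylation with 1-bromobutane-2,3-dione in MeCN gives the 4-(alkylthio)pyrylium bromide F6, and Et3N/PPh3 effect the Eschenmoser sulfide contraction to the ylidene diketone ester F7. NCS chlorinates C5 to give F8. Excess DIBAL-H reduces the ester and both ketones to the triol F9, and buffered Dess–Martin periodinane (4 equiv) reoxidises all three alcohols, which rejoins the route at 12.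

3. Step 14. Acylation of the hindered tertiary α-ketol may be slower than γ-deprotonation of the acylpyridinium ion to a vinylketene, which would scramble the C4′ configuration and the E geometry. The fallback builds the enoate on the core. It sets out from 13: DCC-mediated acylation with 2-(diethoxyphosphoryl)propanoic acid (cat. DMAP, CH2Cl2) gives the phosphonate ester F10. Horner–Wadsworth–Emmons olefination of F10 with (S)-2-methyloctanal 20 (isolated from the Dess–Martin oxidation of 18 and used at once) under LiCl/i-Pr2NEt in MeCN gives the E-enoate, which rejoins the route at 24.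

**Further compounds**
F1 | step 8 | 6-{2-[(tert-butyldimethylsilyl)oxy]-6-methylphenyl}-4-(1-chloro-3-hydroxy-2-oxobutylidene)-4H-pyran-3-carbaldehyde (racemic) | O=CC1=COC(c2c(C)cccc2O[Si](C)(C)C(C)(C)C)=CC1=C(Cl)C(=O)C(C)O
F2 | step 8 | 3-{2-[(tert-butyldimethylsilyl)oxy]-6-methylphenyl}-5-chloro-7,8-dihydroxy-7-methyl-7,8-dihydro-6H-isochromen-6-one (racemic diastereomer mixture) | OC1C2=COC(c3c(C)cccc3O[Si](C)(C)C(C)(C)C)=CC2=C(Cl)C(=O)C1(C)O
F3 | step 8 | racemic 3-{2-[(tert-butyldimethylsilyl)oxy]-6-methylphenyl}-5-chloro-7-hydroxy-7-methyl-6H-isochromene-6,8(7H)-dione | OC1(C)C(=O)C2=COC(c3c(C)cccc3O[Si](C)(C)C(C)(C)C)=CC2=C(Cl)C1=O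
F4 | step 8 | (7R)-3-{2-[(tert-butyldimethylsilyl)oxy]-6-methylphenyl}-5-chloro-7-methyl-6,8-dioxo-7,8-dihydro-6H-isochromen-7-yl (2E,4S)-2,4-dimethyldec-2-enoate | CCCCCC[C@H](C)/C=C(\C)C(=O)O[C@]1(C)C(=O)C2=COC(c3c(C)cccc3O[Si](C)(C)C(C)(C)C)=CC2=C(Cl)C1=O
F5 | step 4 | ethyl 6-{2-[(tert-butyldimethylsilyl)oxy]-6-methylphenyl}-4-thioxo-4H-pyran-3-carboxylate | CCOC(=O)C1=COC(c2c(C)cccc2O[Si](C)(C)C(C)(C)C)=CC1=S
F6 | step 4 | 2-{2-[(tert-butyldimethylsilyl)oxy]-6-methylphenyl}-4-[(2,3-dioxobutyl)sulfanyl]-5-(ethoxycarbonyl)pyrylium bromide | CCOC(=O)c1c[o+]c(-c2c(C)cccc2O[Si](C)(C)C(C)(C)C)cc1SCC(=O)C(C)=O.[Br-]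
F7 | step 4 | ethyl 6-{2-[(tert-butyldimethylsilyl)oxy]-6-methylphenyl}-4-(2,3-dioxobutylidene)-4H-pyran-3-carboxylate | CCOC(=O)C1=COC(c2c(C)cccc2O[Si](C)(C)C(C)(C)C)=CC1=CC(=O)C(C)=O
F8 | step 4 | ethyl 6-{2-[(tert-butyldimethylsilyl)oxy]-6-methylphenyl}-4-(1-chloro-2,3-dioxobutylidene)-4H-pyran-3-carboxylate | CCOC(=O)C1=COC(c2c(C)cccc2O[Si](C)(C)C(C)(C)C)=CC1=C(Cl)C(=O)C(C)=O
F9 | step 4 | 1-chloro-1-[6-{2-[(tert-butyldimethylsilyl)oxy]-6-methylphenyl}-3-(hydroxymethyl)-4H-pyran-4-ylidene]butane-2,3-diol (diastereomer mixture) | OCC1=COC(c2c(C)cccc2O[Si](C)(C)C(C)(C)C)=CC1=C(Cl)C(O)C(C)O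
F10 | step 14 | (7S)-3-{2-[(tert-butyldimethylsilyl)oxy]-6-methylphenyl}-5-chloro-7-methyl-6,8-dioxo-7,8-dihydro-6H-isochromen-7-yl 2-(diethoxyphosphoryl)propanoate | CCOP(=O)(OCC)C(C)C(=O)O[C@@]1(C)C(=O)C2=COC(c3c(C)cccc3O[Si](C)(C)C(C)(C)C)=CC2=C(Cl)C1=O
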